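**Retrosynthetic overview**
1. Target 26 ⇐ tri-tert-butyl ester/silyl ether 25 (acidolysis) ⇐ 7-sulfonyl bicycle 24 (C–S cleavage).
2. 24 ⇐ acyclic diazo triester 21 + phenyl vinyl sulfone 22. One rhodium-catalysed operation closes first the 1,3-dioxane ring (C5–O8 bond, as cyclic carbonyl ylide 23) and then the oxolane ring (C5–C6 and C1–C7 bonds, 1,3-dipolar cycloaddition).
3. 21 ⇐ keto ester 18 + tert-butyl diazoacetate (C4–C5 bond). 18 ⇐ di-tert-butyl D-tartrate (C3, C4 and their carboxyls) acylated with acid 15, whose carboxyl carbon becomes ketal carbon C1.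
4. 15 ⇐ Ireland–Claisen rearrangement of acetate 10 (E-alkene) ⇐ aldehyde 6 + isopropenyl Grignard; 6 ⇐ Evans benzylation (side-chain stereocentre).

Assumption: di-tert-butyl D-tartrate (16) is bought as such; ring atoms are numbered as in 2,8-dioxabicyclo[3.2.1]octane (C1 ketal carbon, O2, C3, C4, C5, C6, C7, O8).

**Route**

Step 1
Reactants: 1 (4R)-4-benzyl-3-propanoyl-1,3-oxazolidin-2-one; 2 benzyl bromide
Product: 4 (4R)-4-benzyl-3-[(2S)-2-methyl-3-phenylpropanoyl]-1,3-oxazolidin-2-one, via sodium enolate 3 (not isolated)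
Conditions: NaN(SiMe3)2, THF, −78 °C; BnBr, −78 → −40 °C
Reagents that add atoms: benzyl bromide, BrCc1ccccc1
Why: Evans asymmetric alkylation, in which the chelated Z-enolate 3 is benzylated on the face opposite the auxiliary benzyl group and so sets the side-chain stereocentre as S.

Step 2
Reactants: 4 (4R)-4-benzyl-3-[(2S)-2-methyl-3-phenylpropanoyl]-1,3-oxazolidin-2-one
Product: 5 (2S)-2-methyl-3-phenylpropan-1-ol
Conditions: LiBH4, MeOH (1 equiv), Et2O, 0 °C
Reagents that add atoms: none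
Why: Reductive cleavage of the N-acyloxazolidinone at the exocyclic carbonyl releases the auxiliary and does not touch the α-stereocentre.

Step 3
Reactants: 5 (2S)-2-methyl-3-phenylpropan-1-ol
Product: 6 (2S)-2-methyl-3-phenylpropanal
Conditions: TEMPO (10 mol %), PhI(OAc)2, CH2Cl2, rt; used crude
Reagents that add atoms: none
Why: Oxoammonium (TEMPO) oxidation stops at the aldehyde under base-free conditions, so the epimerisable α-centre is kept.

Step 4
Reactants: 6 (2S)-2-methyl-3-phenylpropanal; 7 isopropenylmagnesium bromide; 8 acetic anhydride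
Product: 10 (4S)-2,4-dimethyl-5-phenylpent-1-en-3-yl acetate (C3 epimers), via magnesium alkoxide 9 (not isolated)
Conditions: THF, −78 → 0 °C; then Ac2O, DMAP (cat.), 0 °C → rt
Reagents that add atoms: isopropenylmagnesium bromide, CC(=C)[Mg]Br; acetic anhydride, CC(=O)OC(C)=O
Why: Grignard 1,2-addition followed by O-acetylation of the alkoxide in the same flask; the carbinol centre forms as a mixture, which does not matter because step 5 destroys it.

Step 5
Reactants: 10 (4S)-2,4-dimethyl-5-phenylpent-1-en-3-yl acetate; 11 chlorotrimethylsilane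
Product: 15 (4E,6S)-4,6-dimethyl-7-phenylhept-4-enoic acid, via lithium enolate 12 (not isolated), via silyl ketene acetal 13 (not isolated), via trimethylsilyl ester 14 (not isolated)
Conditions: LiN(iPr)2, THF, −78 °C; Me3SiCl/Et3N, −78 °C → rt, then 60 °C; 1 M HCl work-up
Reagents that add atoms: none
Why: Ireland–Claisen rearrangement through a chair transition state with the CH(CH3)CH2Ph group equatorial gives the E trisubstituted alkene and the two-carbon acid chain, while the S centre is a spectator.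

Step 6
Reactants: 15 (4E,6S)-4,6-dimethyl-7-phenylhept-4-enoic acid; 16 di-tert-butyl (2S,3S)-2,3-dihydroxybutanedioate (2.5 equiv)
Product: 17 di-tert-butyl (2S,3S)-2-{[(4E,6S)-4,6-dimethyl-7-phenylhept-4-enoyl]oxy}-3-hydroxybutanedioate
Conditions: EDC·HCl, DMAP (cat.), CH2Cl2, 0 °C → rt
Reagents that add atoms: none
Why: Steglich esterification of a C2-symmetric diol, so either hydroxyl gives the same monoester and the excess diol (recovered) suppresses diacylation.

Step 7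
Reactants: 17 di-tert-butyl (2S,3S)-2-{[(4E,6S)-4,6-dimethyl-7-phenylhept-4-enoyl]oxy}-3-hydroxybutanedioate
Product: 18 di-tert-butyl (2S)-2-{[(4E,6S)-4,6-dimethyl-7-phenylhept-4-enoyl]oxy}-3-oxobutanedioate
Conditions: Dess–Martin periodinane, NaHCO3, CH2Cl2, 0 °C → rt; used at once without chromatography
Reagents that add atoms: none
Why: Dess–Martin oxidation of the remaining secondary alcohol gives the α-keto ester under buffered neutral conditions, which limits enolisation of the acidic C3–H.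

Step 8
Reactants: 18 di-tert-butyl (2S)-2-{[(4E,6S)-4,6-dimethyl-7-phenylhept-4-enoyl]oxy}-3-oxobutanedioate; 19 tert-butyl diazoacetate; 11 chlorotrimethylsilane
Product: 21 tri-tert-butyl (2R,3S)-1-diazo-3-{[(4E,6S)-4,6-dimethyl-7-phenylhept-4-enoyl]oxy}-2-[(trimethylsilyl)oxy]propane-1,2,3-tricarboxylate, via lithium aldolate 20 (not isolated)
Conditions: 19, LiN(SiMe3)2, THF, −78 °C; add 18, −78 °C; then Me3SiCl, −78 → −20 °C
Reagents that add atoms: tert-butyl diazoacetate, [N-]=[N+]=CC(=O)OC(C)(C)C; chlorotrimethylsilane, C[Si](C)(C)Cl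
Why: Aldol-type addition of lithiated 19 to the very electrophilic ketone of the α-keto ester, where in the lithium-bridged (Cram chelate) arrangement of the ketone oxygen and the C3 acyloxy oxygen the nucleophile enters anti to the bulky C3 tert-butoxycarbonyl group, setting the quaternary centre as 2R in 21 (C4 S of the target), and aldolate 20 is silylated in the same flask to block retro-aldol cleavage and acyl migration.

Step 9
Reactants: 21 tri-tert-butyl (2R,3S)-1-diazo-3-{[(4E,6S)-4,6-dimethyl-7-phenylhept-4-enoyl]oxy}-2-[(trimethylsilyl)oxy]propane-1,2,3-tricarboxylate; 22 phenyl vinyl sulfone (3 equiv)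
Product: 24 tri-tert-butyl (1S,3S,4S,5R)-1-[(3E,5S)-3,5-dimethyl-6-phenylhex-3-en-1-yl]-7-(phenylsulfonyl)-4-[(trimethylsilyl)oxy]-2,8-dioxabicyclo[3.2.1]octane-3,4,5-tricarboxylate (C7 epimers), via carbonyl ylide 23 (not isolated)
Conditions: Rh2(OAc)4 (5 mol %), benzene, reflux, slow addition of 21
Reagents that add atoms: phenyl vinyl sulfone, C=CS(=O)(=O)c1ccccc1
Why: Tandem carbonyl ylide formation–1,3-dipolar cycloaddition, in which loss of N2 at rhodium gives a carbene at C5 that is captured by the unhindered acyl carbonyl oxygen (six-membered closure) to give ylide 23, which adds to the electron-poor alkene on the face anti to the pseudoaxial C4 silyloxy group (half-chair with the C3 ester pseudoequatorial), so that both rings and the C1 (S) and C5 (R) centres arise together; the ester-bearing ylide carbon C5 bonds to the CH2 terminus of 22, and all sulfone regio- and stereoisomers converge in step 10.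

Step 10
Reactants: 24 tri-tert-butyl (1S,3S,4S,5R)-1-[(3E,5S)-3,5-dimethyl-6-phenylhex-3-en-1-yl]-7-(phenylsulfonyl)-4-[(trimethylsilyl)oxy]-2,8-dioxabicyclo[3.2.1]octane-3,4,5-tricarboxylate
Product: 25 tri-tert-butyl (1S,3S,4S,5R)-1-[(3E,5S)-3,5-dimethyl-6-phenylhex-3-en-1-yl]-4-[(trimethylsilyl)oxy]-2,8-dioxabicyclo[3.2.1]octane-3,4,5-tricarboxylate
Conditions: 6 % Na(Hg), Na2HPO4, MeOH/THF, −20 °C
Reagents that add atoms: none
Why: Reductive desulfonylation by electron transfer from sodium amalgam, with the C7 carbanion protonated by buffered methanol faster than it can expel a ring oxygen; esters, silyl ether and the trisubstituted alkene are inert.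

Step 11
Reactants: 25 tri-tert-butyl (1S,3S,4S,5R)-1-[(3E,5S)-3,5-dimethyl-6-phenylhex-3-en-1-yl]-4-[(trimethylsilyl)oxy]-2,8-dioxabicyclo[3.2.1]octane-3,4,5-tricarboxylate
Product: 26 (1S,3S,4S,5R)-1-[(3E,5S)-3,5-dimethyl-6-phenylhex-3-en-1-yl]-4-hydroxy-2,8-dioxabicyclo[3.2.1]octane-3,4,5-tricarboxylic acid
Conditions: CF3CO2H/CH2Cl2 (1:3), 0 °C → rt
Reagents that add atoms: none
Why: Acidolysis of the three tert-butyl esters (loss of isobutene) and of the silyl ether, under which the electron-poor bicyclic ketal and all stereocentres are stable.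

**Compound list**
1 | (4R)-4-benzyl-3-propanoyl-1,3-oxazolidin-2-one | CCC(=O)N1[C@H](Cc2ccccc2)COC1=O | starting material
2 | benzyl bromide | BrCc1ccccc1 | starting material
3 | sodium (Z)-1-[(4R)-4-benzyl-2-oxo-1,3-oxazolidin-3-yl]prop-1-en-1-olate | C/C=C(\[O-])N1[C@H](Cc2ccccc2)COC1=O.[Na+] | intermediate (not isolated)
4 | (4R)-4-benzyl-3-[(2S)-2-methyl-3-phenylpropanoyl]-1,3-oxazolidin-2-one | C[C@@H](Cc1ccccc1)C(=O)N1[C@H](Cc2ccccc2)COC1=O | intermediate
5 | (2S)-2-methyl-3-phenylpropan-1-ol | C[C@@H](Cc1ccccc1)CO | intermediate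
6 | (2S)-2-methyl-3-phenylpropanal | C[C@@H](Cc1ccccc1)C=O | intermediate
7 | isopropenylmagnesium bromide | CC(=C)[Mg]Br | starting material
8 | acetic anhydride | CC(=O)OC(C)=O | starting material
9 | bromomagnesium (4S)-2,4-dimethyl-5-phenylpent-1-en-3-olate (C3 epimers) | C[C@@H](Cc1ccccc1)C(O[Mg]Br)C(C)=C | intermediate (not isolated)
10 | (4S)-2,4-dimethyl-5-phenylpent-1-en-3-yl acetate (C3 epimers) | C[C@@H](Cc1ccccc1)C(OC(C)=O)C(C)=C | intermediate
11 | chlorotrimethylsilane | C[Si](C)(C)Cl | starting material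
12 | lithium 1-{[(4S)-2,4-dimethyl-5-phenylpent-1-en-3-yl]oxy}ethen-1-olate | C[C@@H](Cc1ccccc1)C(OC(=C)[O-])C(C)=C.[Li+] | intermediate (not isolated)
13 | trimethyl[(1-{[(4S)-2,4-dimethyl-5-phenylpent-1-en-3-yl]oxy}ethenyl)oxy]silane | C[C@@H](Cc1ccccc1)C(OC(=C)O[Si](C)(C)C)C(C)=C | intermediate (not isolated)
14 | trimethylsilyl (4E,6S)-4,6-dimethyl-7-phenylhept-4-enoate | C/C(=C\[C@@H](C)Cc1ccccc1)CCC(=O)O[Si](C)(C)C | intermediate (not isolated)
15 | (4E,6S)-4,6-dimethyl-7-phenylhept-4-enoic acid | C/C(=C\[C@@H](C)Cc1ccccc1)CCC(=O)O | intermediate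
16 | di-tert-butyl (2S,3S)-2,3-dihydroxybutanedioate (di-tert-butyl D-tartrate) | CC(C)(C)OC(=O)[C@@H](O)[C@H](O)C(=O)OC(C)(C)C | starting material
17 | di-tert-butyl (2S,3S)-2-{[(4E,6S)-4,6-dimethyl-7-phenylhept-4-enoyl]oxy}-3-hydroxybutanedioate | C/C(=C\[C@@H](C)Cc1ccccc1)CCC(=O)O[C@H](C(=O)OC(C)(C)C)[C@H](O)C(=O)OC(C)(C)C | intermediate
18 | di-tert-butyl (2S)-2-{[(4E,6S)-4,6-dimethyl-7-phenylhept-4-enoyl]oxy}-3-oxobutanedioate | C/C(=C\[C@@H](C)Cc1ccccc1)CCC(=O)O[C@H](C(=O)OC(C)(C)C)C(=O)C(=O)OC(C)(C)C | intermediate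
19 | tert-butyl diazoacetate | [N-]=[N+]=CC(=O)OC(C)(C)C | starting material
20 | lithium aldolate: tri-tert-butyl (2R,3S)-1-diazo-3-{[(4E,6S)-4,6-dimethyl-7-phenylhept-4-enoyl]oxy}-2-oxidopropane-1,2,3-tricarboxylate, lithium salt | C/C(=C\[C@@H](C)Cc1ccccc1)CCC(=O)O[C@H](C(=O)OC(C)(C)C)[C@@]([O-])(C(=O)OC(C)(C)C)C(=[N+]=[N-])C(=O)OC(C)(C)C.[Li+] | intermediate (not isolated)
21 | tri-tert-butyl (2R,3S)-1-diazo-3-{[(4E,6S)-4,6-dimethyl-7-phenylhept-4-enoyl]oxy}-2-[(trimethylsilyl)oxy]propane-1,2,3-tricarboxylate | C/C(=C\[C@@H](C)Cc1ccccc1)CCC(=O)O[C@H](C(=O)OC(C)(C)C)[C@@](O[Si](C)(C)C)(C(=O)OC(C)(C)C)C(=[N+]=[N-])C(=O)OC(C)(C)C | intermediate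
22 | phenyl vinyl sulfone | C=CS(=O)(=O)c1ccccc1 | starting material
23 | cyclic carbonyl ylide: 4,5,6-tris(tert-butoxycarbonyl)-2-[(3E,5S)-3,5-dimethyl-6-phenylhex-3-en-1-yl]-5-[(trimethylsilyl)oxy]-4,5-dihydro-1,3-dioxin-1-ium-6-ide, the two sp3 ring carbons configured as in 21 | C/C(=C\[C@@H](C)Cc1ccccc1)CCC1=[O+][C-](C(=O)OC(C)(C)C)[C@](O[Si](C)(C)C)(C(=O)OC(C)(C)C)[C@@H](C(=O)OC(C)(C)C)O1 | intermediate (not isolated)
24 | tri-tert-butyl (1S,3S,4S,5R)-1-[(3E,5S)-3,5-dimethyl-6-phenylhex-3-en-1-yl]-7-(phenylsulfonyl)-4-[(trimethylsilyl)oxy]-2,8-dioxabicyclo[3.2.1]octane-3,4,5-tricarboxylate (C7 epimers) | C/C(=C\[C@@H](C)Cc1ccccc1)CC[C@@]12C(S(=O)(=O)c3ccccc3)C[C@@](C(=O)OC(C)(C)C)(O1)[C@](O[Si](C)(C)C)(C(=O)OC(C)(C)C)[C@@H](C(=O)OC(C)(C)C)O2 | intermediate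
25 | tri-tert-butyl (1S,3S,4S,5R)-1-[(3E,5S)-3,5-dimethyl-6-phenylhex-3-en-1-yl]-4-[(trimethylsilyl)oxy]-2,8-dioxabicyclo[3.2.1]octane-3,4,5-tricarboxylate | C/C(=C\[C@@H](C)Cc1ccccc1)CC[C@@]12CC[C@@](C(=O)OC(C)(C)C)(O1)[C@](O[Si](C)(C)C)(C(=O)OC(C)(C)C)[C@@H](C(=O)OC(C)(C)C)O2 | intermediate
26 | (1S,3S,4S,5R)-1-[(3E,5S)-3,5-dimethyl-6-phenylhex-3-en-1-yl]-4-hydroxy-2,8-dioxabicyclo[3.2.1]octane-3,4,5-tricarboxylic acid | C/C(=C\[C@@H](C)Cc1ccccc1)CC[C@@]12CC[C@@](C(=O)O)(O1)[C@](O)(C(=O)O)[C@@H](C(=O)O)O2 | target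

**Totals**
Total steps: 11. Longest linear sequence: 11 steps (1 → 26).

**Steps most likely to fail and fallbacks**

Step 9. The ester-derived ylide 23 may form or be trapped inefficiently by the singly activated alkene 22, and the facial selectivity rests on the half-chair argument. The fallback sets out from 21 and comes back at 26, building the rings one after the other without a cycloaddition. Rh2(OAc)4 with propylene oxide as oxygen donor converts the diazo carbon into a ketone, giving the α-keto ester F1. Allylboronic acid pinacol ester adds to this ketone to give the tertiary homoallylic alcohol F2 (C5 epimers separated). Excess Cp2Ti(μ-Cl)(μ-CH2)AlMe2 in THF/pyridine methylenates the acyl ester carbonyl and closes the resulting enol ether onto the allyl group (olefinic ester cyclisation), giving the seven-membered cyclic enol ether F3. CF3CO2H in CH2Cl2 then protonates the enol ether, the C5 hydroxyl closes onto the C1 oxocarbenium ion, and the same acid cleaves the esters and the silyl ether to give 26.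

Step 8. The C3–H of 18 is flanked by a ketone and an ester, so enolisation can erode C3 or consume the nucleophile. The acyloxy oxygen is also a weak chelator, so a polar Felkin–Anh pathway could give the C4 epimer. The fallback sets out from 16 and comes back at 21, using an ether oxygen that chelates firmly and introducing the acyl group afterwards. Bu2SnO, then 4-methoxybenzyl chloride and CsF, give the mono(4-methoxybenzyl) ether F4. Dess–Martin oxidation gives the keto ester F5. Precomplexation with MgBr2·OEt2 (five-membered chelate of ketone and ether oxygens) and addition of lithiated 19 give the diazo alcohol F6. DDQ in buffered wet CH2Cl2 removes the benzyl ether to give the diol F7. Steglich esterification of the secondary hydroxyl with 15 gives the hydroxy ester F8, and Me3SiCl (11) with imidazole gives 21.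

Step 10. The transient C7 carbanion has two C1–O bonds in the β-position and could open the ketal instead of being protonated. The fallback sets out from 21 and comes back at 25, delivering C6–C7 as an acetylene equivalent so that the reduction expels sulfinate, a far better leaving group than alkoxide. (E)-1,2-bis(phenylsulfonyl)ethene replaces 22 in the Rh2(OAc)4 reaction and gives the vicinal disulfone F9. Na(Hg) in buffered methanol eliminates both sulfonyl groups to give the 6,7-alkene F10. Diimide (KO2CN=NCO2K, AcOH, MeOH) reduces only the strained disubstituted ring alkene and leaves the trisubstituted side-chain alkene, giving 25.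

**Further compounds**
F1 | step 9 | tri-tert-butyl (2S,3S)-3-{[(4E,6S)-4,6-dimethyl-7-phenylhept-4-enoyl]oxy}-1-oxo-2-[(trimethylsilyl)oxy]propane-1,2,3-tricarboxylate | C/C(=C\[C@@H](C)Cc1ccccc1)CCC(=O)O[C@H](C(=O)OC(C)(C)C)[C@@](O[Si](C)(C)C)(C(=O)OC(C)(C)C)C(=O)C(=O)OC(C)(C)C
F2 | step 9 | tri-tert-butyl (1S,2S,3R)-1-{[(4E,6S)-4,6-dimethyl-7-phenylhept-4-enoyl]oxy}-3-hydroxy-2-[(trimethylsilyl)oxy]hex-5-ene-1,2,3-tricarboxylate | C/C(=C\[C@@H](C)Cc1ccccc1)CCC(=O)O[C@H](C(=O)OC(C)(C)C)[C@@](O[Si](C)(C)C)(C(=O)OC(C)(C)C)[C@](O)(CC=C)C(=O)OC(C)(C)C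
F3 | step 9 | tri-tert-butyl (2S,3S,4R)-7-[(3E,5S)-3,5-dimethyl-6-phenylhex-3-en-1-yl]-4-hydroxy-3-[(trimethylsilyl)oxy]-2,3,4,5-tetrahydrooxepine-2,3,4-tricarboxylate | C/C(=C\[C@@H](C)Cc1ccccc1)CCC1=CC[C@](O)(C(=O)OC(C)(C)C)[C@](O[Si](C)(C)C)(C(=O)OC(C)(C)C)[C@@H](C(=O)OC(C)(C)C)O1
F4 | step 8 | di-tert-butyl (2S,3S)-2-hydroxy-3-[(4-methoxybenzyl)oxy]butanedioate | COc1ccc(CO[C@H](C(=O)OC(C)(C)C)[C@H](O)C(=O)OC(C)(C)C)cc1
F5 | step 8 | di-tert-butyl (2S)-2-[(4-methoxybenzyl)oxy]-3-oxobutanedioate | COc1ccc(CO[C@H](C(=O)OC(C)(C)C)C(=O)C(=O)OC(C)(C)C)cc1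
F6 | step 8 | tri-tert-butyl (2R,3S)-1-diazo-2-hydroxy-3-[(4-methoxybenzyl)oxy]propane-1,2,3-tricarboxylate | COc1ccc(CO[C@H](C(=O)OC(C)(C)C)[C@@](O)(C(=O)OC(C)(C)C)C(=[N+]=[N-])C(=O)OC(C)(C)C)cc1
F7 | step 8 | tri-tert-butyl (2R,3S)-1-diazo-2,3-dihydroxypropane-1,2,3-tricarboxylate | O[C@H](C(=O)OC(C)(C)C)[C@@](O)(C(=O)OC(C)(C)C)C(=[N+]=[N-])C(=O)OC(C)(C)C
F8 | step 8 | tri-tert-butyl (2R,3S)-1-diazo-3-{[(4E,6S)-4,6-dimethyl-7-phenylhept-4-enoyl]oxy}-2-hydroxypropane-1,2,3-tricarboxylate | C/C(=C\[C@@H](C)Cc1ccccc1)CCC(=O)O[C@H](C(=O)OC(C)(C)C)[C@@](O)(C(=O)OC(C)(C)C)C(=[N+]=[N-])C(=O)OC(C)(C)C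
F9 | step 10 | tri-tert-butyl (1S,3S,4S,5R)-1-[(3E,5S)-3,5-dimethyl-6-phenylhex-3-en-1-yl]-6,7-bis(phenylsulfonyl)-4-[(trimethylsilyl)oxy]-2,8-dioxabicyclo[3.2.1]octane-3,4,5-tricarboxylate (trans disulfone) | C/C(=C\[C@@H](C)Cc1ccccc1)CC[C@@]12C(S(=O)(=O)c3ccccc3)C(S(=O)(=O)c3ccccc3)[C@@](C(=O)OC(C)(C)C)(O1)[C@](O[Si](C)(C)C)(C(=O)OC(C)(C)C)[C@@H](C(=O)OC(C)(C)C)O2
F10 | step 10 | tri-tert-butyl (1S,3S,4S,5R)-1-[(3E,5S)-3,5-dimethyl-6-phenylhex-3-en-1-yl]-4-[(trimethylsilyl)oxy]-2,8-dioxabicyclo[3.2.1]oct-6-ene-3,4,5-tricarboxylate | C/C(=C\[C@@H](C)Cc1ccccc1)CC[C@@]12C=C[C@@](C(=O)OC(C)(C)C)(O1)[C@](O[Si](C)(C)C)(C(=O)OC(C)(C)C)[C@@H](C(=O)OC(C)(C)C)O2
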